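## Retrosynthetic overview

1. The last bond is the aryl ether C1–O, made by Mitsunobu coupling of purchased umbelliferone with a primary epoxy alcohol.
2. The hydroxy-γ-lactone is the last ring formed: hydride opening of an epoxy δ-lactone frees the C5 oxygen, which transacylates onto the lactic-acid carbonyl C8.
3. The oxirane comes from peroxide epoxidation of a 4-methyl-5,6-dihydro-2H-pyran-2-one, anti to its ring substituent (C5 controls C2 and C3).
4. Key step: the dihydropyranone ring is made by an oxa-Diels–Alder cycloaddition of a lactic-acid-derived aldehyde with a 1-methoxy-1-silyloxy-3-methyl diene. It forms C4–C5, locks the cis (neryl-type) C2=C3 geometry and sets C5.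
5. The aldehyde carries C7 from (S)-lactic acid (pivalaldehyde acetal, allylation anti to tert-butyl, ozonolysis). Ring order: dioxolanone (temporary), dihydropyranone, oxirane, butyrolactone.

Convention: C1 to C8 label the side chain of the target from the OCH2 carbon (C1) to the lactone carbonyl (C8).

## Route

Step 1
Reactants: 1 (S)-lactic acid; 2 pivalaldehyde (2,2-dimethylpropanal)
Product: 3 (2S,5S)-2-tert-butyl-5-methyl-1,3-dioxolan-4-one
Conditions: TsOH·H2O (cat.), H2SO4 (cat.), pentane, reflux (Dean–Stark); crystallization from pentane, −78 °C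
Reagents that add atoms: none
Why: Acid-catalysed acetalization with azeotropic removal of water, in which the lactic acid center steers the new acetal carbon to the cis (2S,5S) isomer (about 4:1, thermodynamic), purified by low-temperature crystallization.

Step 2
Reactants: 3 (2S,5S)-2-tert-butyl-5-methyl-1,3-dioxolan-4-one; 4 allyl bromide (3-bromoprop-1-ene)
Product: 6 (2S,5R)-2-tert-butyl-5-methyl-5-(prop-2-en-1-yl)-1,3-dioxolan-4-one, via lithium enolate 5 (not isolated)
Conditions: LiN(iPr)2 (1.05 equiv), THF, −78 °C; then allyl bromide, −78 → −30 °C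
Reagents that add atoms: none
Why: Seebach alkylation (self-regeneration of the stereocenter), in which the planar enolate is attacked anti to the tert-butyl group so that allyl replaces H with retention and the quaternary center has the configuration needed for C7.

Step 3
Reactants: 6 (2S,5R)-2-tert-butyl-5-methyl-5-(prop-2-en-1-yl)-1,3-dioxolan-4-one
Product: 8 2-[(2S,4R)-2-tert-butyl-4-methyl-5-oxo-1,3-dioxolan-4-yl]acetaldehyde, via secondary ozonide 7 (not isolated)
Conditions: O3, CH2Cl2, −78 °C; then Me2S, −78 °C → rt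
Reagents that add atoms: ozone, [O-][O+]=O
Why: Ozonolysis with reductive work-up cuts the terminal alkene to the aldehyde without touching either stereocenter.

Step 4
Reactants: 9 methyl 3-methylbut-2-enoate
Product: 11 [(1-methoxy-3-methylbuta-1,3-dien-1-yl)oxy]trimethylsilane, via lithium dienolate 10 (not isolated)
Conditions: LiN(iPr)2, THF, −78 °C; then Me3SiCl, −78 °C → rt; distillation
Reagents that add atoms: chlorotrimethylsilane, C[Si](C)(C)Cl
Why: Kinetic γ-deprotonation of the β,β-dimethylacrylate gives the extended enolate, which is O-silylated to the electron-rich silyl ketene acetal diene (no stereocenter formed).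

Step 5
Reactants: 8 2-[(2S,4R)-2-tert-butyl-4-methyl-5-oxo-1,3-dioxolan-4-yl]acetaldehyde; 11 [(1-methoxy-3-methylbuta-1,3-dien-1-yl)oxy]trimethylsilane
Product: 13 (6S)-6-{[(2S,4R)-2-tert-butyl-4-methyl-5-oxo-1,3-dioxolan-4-yl]methyl}-4-methyl-5,6-dihydro-2H-pyran-2-one, via ortho ester cycloadduct 12 (not isolated)
Conditions: MgBr2·OEt2 (1.2 equiv), CH2Cl2, −78 → −20 °C; then 0.5 M HCl, THF, 0 °C
Reagents that add atoms: none
Why: Lewis-acid-promoted hetero-Diels–Alder (oxa-[4+2]) cycloaddition of the aldehyde with the diene forms C4–C5 and the ring that forces the cis C2=C3 geometry, and C5 is set by the lactic-acid-derived C7 because magnesium chelates the aldehyde oxygen and the ring ether oxygen so that the diene adds to the chelate face opposite the carbonyl arm of the dioxolanone (the face of the small C-methyl group).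

Step 6
Reactants: 13 (6S)-6-{[(2S,4R)-2-tert-butyl-4-methyl-5-oxo-1,3-dioxolan-4-yl]methyl}-4-methyl-5,6-dihydro-2H-pyran-2-one
Product: 14 (1R,4S,6R)-4-{[(2S,4R)-2-tert-butyl-4-methyl-5-oxo-1,3-dioxolan-4-yl]methyl}-6-methyl-3,7-dioxabicyclo[4.1.0]heptan-2-one
Conditions: t-BuOOH (1.5 equiv), n-BuLi (1.4 equiv) to give t-BuOOLi, THF, −78 → −10 °C; then H2O
Reagents that add atoms: tert-butyl hydroperoxide, CC(C)(C)OO
Why: Nucleophilic (Weitz–Scheffer type) epoxidation in which the peroxide adds axially to the β-carbon of the half-chair lactone, anti to the pseudo-equatorial ring substituent, so the oxirane is trans to the side chain and C2 and C3 are set by C5.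

Step 7
Reactants: 14 (1R,4S,6R)-4-{[(2S,4R)-2-tert-butyl-4-methyl-5-oxo-1,3-dioxolan-4-yl]methyl}-6-methyl-3,7-dioxabicyclo[4.1.0]heptan-2-one
Product: 16 (3R,5R)-3-hydroxy-5-{[(2R,3S)-3-(hydroxymethyl)-2-methyloxiran-2-yl]methyl}-3-methyloxolan-2-one, via epoxy diol 15 (not isolated)
Conditions: NaBH4 (2.5 equiv), EtOH–THF, −10 → 0 °C; then H2O
Reagents that add atoms: none
Why: Borohydride reduction of the activated glycidic δ-lactone to the primary alcohol spares the hindered dioxolanone carbonyl, and the freed C5 alkoxide then closes the γ-lactone by 5-exo-trig transacylation with loss of pivalaldehyde, leaving every stereocenter untouched.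

Step 8
Reactants: 16 (3R,5R)-3-hydroxy-5-{[(2R,3S)-3-(hydroxymethyl)-2-methyloxiran-2-yl]methyl}-3-methyloxolan-2-one; 17 umbelliferone (7-hydroxy-2H-chromen-2-one)
Product: 18 7-{[(2S,3R)-3-{[(2R,4R)-4-hydroxy-4-methyl-5-oxooxolan-2-yl]methyl}-3-methyloxiran-2-yl]methoxy}-2H-chromen-2-one
Conditions: PPh3, DIAD, THF, 0 °C → rt
Reagents that add atoms: none
Why: Mitsunobu etherification in which only the primary alcohol is activated and displaced by the acidic phenol at the CH2 carbon, while the tertiary alcohol, the epoxide and both lactones are inert, so no stereocenter changes.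

## Compound list

1 | (S)-lactic acid | C[C@H](O)C(=O)O | starting material
2 | pivalaldehyde (2,2-dimethylpropanal) | CC(C)(C)C=O | starting material
3 | (2S,5S)-2-tert-butyl-5-methyl-1,3-dioxolan-4-one | C[C@@H]1O[C@H](C(C)(C)C)OC1=O | intermediate
4 | allyl bromide (3-bromoprop-1-ene) | C=CCBr | starting material
5 | lithium (2S)-2-tert-butyl-5-methyl-1,3-dioxol-4-olate | CC1=C(O[Li])O[C@@H](C(C)(C)C)O1 | intermediate
6 | (2S,5R)-2-tert-butyl-5-methyl-5-(prop-2-en-1-yl)-1,3-dioxolan-4-one | C[C@]1(CC=C)O[C@H](C(C)(C)C)OC1=O | intermediate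
7 | (2S,5R)-2-tert-butyl-5-methyl-5-(1,2,4-trioxolan-3-ylmethyl)-1,3-dioxolan-4-one (both epimers at the trioxolane carbon) | C[C@]1(CC2OCOO2)O[C@H](C(C)(C)C)OC1=O | intermediate
8 | 2-[(2S,4R)-2-tert-butyl-4-methyl-5-oxo-1,3-dioxolan-4-yl]acetaldehyde | C[C@]1(CC=O)O[C@H](C(C)(C)C)OC1=O | intermediate
9 | methyl 3-methylbut-2-enoate | COC(=O)C=C(C)C | starting material
10 | lithium 1-methoxy-3-methylbuta-1,3-dien-1-olate | [Li]OC(OC)=CC(C)=C | intermediate
11 | [(1-methoxy-3-methylbuta-1,3-dien-1-yl)oxy]trimethylsilane (ketene acetal geometry not defined) | COC(O[Si](C)(C)C)=CC(C)=C | intermediate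
12 | (2S,5R)-2-tert-butyl-5-{[(2S)-6-methoxy-4-methyl-6-(trimethylsilyloxy)-3,6-dihydro-2H-pyran-2-yl]methyl}-5-methyl-1,3-dioxolan-4-one (both epimers at the ortho ester carbon) | CC1=CC(OC)(O[Si](C)(C)C)O[C@H](C[C@@]2(C)O[C@H](C(C)(C)C)OC2=O)C1 | intermediate
13 | (6S)-6-{[(2S,4R)-2-tert-butyl-4-methyl-5-oxo-1,3-dioxolan-4-yl]methyl}-4-methyl-5,6-dihydro-2H-pyran-2-one | CC1=CC(=O)O[C@H](C[C@@]2(C)O[C@H](C(C)(C)C)OC2=O)C1 | intermediate
14 | (1R,4S,6R)-4-{[(2S,4R)-2-tert-butyl-4-methyl-5-oxo-1,3-dioxolan-4-yl]methyl}-6-methyl-3,7-dioxabicyclo[4.1.0]heptan-2-one | C[C@]1(C[C@@H](C[C@@]2(C)O[C@H](C(C)(C)C)OC2=O)OC3=O)O[C@H]13 | intermediate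
15 | (2S,5R)-2-tert-butyl-5-{(2S)-2-hydroxy-3-[(2R,3S)-3-(hydroxymethyl)-2-methyloxiran-2-yl]propyl}-5-methyl-1,3-dioxolan-4-one | C[C@]1(C[C@H](O)C[C@@]2(C)O[C@H](C(C)(C)C)OC2=O)O[C@H]1CO | intermediate
16 | (3R,5R)-3-hydroxy-5-{[(2R,3S)-3-(hydroxymethyl)-2-methyloxiran-2-yl]methyl}-3-methyloxolan-2-one | C[C@]1(C[C@H]2C[C@@](C)(O)C(=O)O2)O[C@H]1CO | intermediate
17 | umbelliferone (7-hydroxy-2H-chromen-2-one) | Oc1ccc2ccc(=O)oc2c1 | starting material
18 | 7-{[(2S,3R)-3-{[(2R,4R)-4-hydroxy-4-methyl-5-oxooxolan-2-yl]methyl}-3-methyloxiran-2-yl]methoxy}-2H-chromen-2-one (CNP0246010.5) | C[C@]1(C[C@H]2C[C@@](C)(O)C(=O)O2)O[C@H]1COc1ccc2ccc(=O)oc2c1 | target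

## Step count and risks

Total step count: 8.
Longest linear sequence: 7 steps (steps 1, 2, 3, 5, 6, 7, 8); step 4 makes the diene separately.

The three steps most likely to fail:

Step 5, the cycloaddition. The 1,3-induction from the fully substituted C7 is the least secure stereochemical event of the route; the chelate model is a rationale, not a precedent. The neopentyl-type aldehyde may also react slowly. Fallback: relay through a tertiary β-alkoxy center, where 1,3-anti addition to the aldehyde is the normal outcome, and add the C-methyl group last on the γ-lactone, anti to the C5 side chain. It sets out from diene 11. Commercial 2-[(4R)-2,2-dimethyl-5-oxo-1,3-dioxolan-4-yl]acetic acid F1 (the acetonide of (R)-malic acid) is reduced with BH3·SMe2 to (5R)-5-(2-hydroxyethyl)-2,2-dimethyl-1,3-dioxolan-4-one F2 and oxidized with Dess–Martin periodinane to 2-[(4R)-2,2-dimethyl-5-oxo-1,3-dioxolan-4-yl]acetaldehyde F3. Cycloaddition of F3 with 11 as in step 5 gives (6S)-6-{[(4R)-2,2-dimethyl-5-oxo-1,3-dioxolan-4-yl]methyl}-4-methyl-5,6-dihydro-2H-pyran-2-one F4. Epoxidation as in step 6 gives (1R,4R,6R)-4-{[(4R)-2,2-dimethyl-5-oxo-1,3-dioxolan-4-yl]methyl}-6-methyl-3,7-dioxabicyclo[4.1.0]heptan-2-one F5, and borohydride reduction as in step 7 gives (3R,5R)-3-hydroxy-5-{[(2R,3S)-3-(hydroxymethyl)-2-methyloxiran-2-yl]methyl}oxolan-2-one F6. Deprotonation of F6 with LiN(iPr)2 (3.3 equiv, THF–DMPU, −78 °C) and C-methylation with MeI, which enters the lactone enolate trans to the C5 substituent, comes back to the route at 16.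

Step 6, the epoxidation. Conjugate addition of the peroxide to a β,β-disubstituted unsaturated lactone is slow, and the peroxide anion can attack the dioxolanone carbonyl instead. Fallback: reduce first, then epoxidize an electron-rich alkene with an electrophilic oxidant while it is still held in the six-membered ring. It sets out from 13. iBu2AlH (1.1 equiv, CH2Cl2, −78 °C) gives (2S,5R)-2-tert-butyl-5-{[(2S)-6-hydroxy-4-methyl-3,6-dihydro-2H-pyran-2-yl]methyl}-5-methyl-1,3-dioxolan-4-one F7 (lactol, both anomers). Dimethyldioxirane (acetone, −20 °C) attacks the trisubstituted alkene anti to the ring substituent to give (2S,5R)-2-tert-butyl-5-{[(1R,4S,6R)-2-hydroxy-6-methyl-3,7-dioxabicyclo[4.1.0]heptan-4-yl]methyl}-5-methyl-1,3-dioxolan-4-one F8. NaBH4 in EtOH then reduces the lactol and starts the transacylation of step 7, which comes back to the route at 16.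

Step 7, the reduction. The dioxolanone or the product lactone may be over-reduced, and the hydride must discriminate between three acyl groups. Fallback: separate the acyl transfer from the hydride step. It sets out from 14. NaOMe (0.2 equiv) in MeOH at 0 °C opens the glycidic δ-lactone as its methyl ester, and the freed C5 alkoxide closes the γ-lactone with loss of pivalaldehyde, giving methyl (2R,3R)-3-{[(2R,4R)-4-hydroxy-4-methyl-5-oxooxolan-2-yl]methyl}-3-methyloxirane-2-carboxylate F9. The glycidic ester alone is then reduced (NaBH4, CaCl2, THF–EtOH, −10 °C), because the lactone carbonyl is flanked by a fully substituted carbon, and this comes back to the route at 16.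

## Further compounds

F1 | step 5 | 2-[(4R)-2,2-dimethyl-5-oxo-1,3-dioxolan-4-yl]acetic acid | OC(=O)C[C@H]1OC(C)(C)OC1=O
F2 | step 5 | (5R)-5-(2-hydroxyethyl)-2,2-dimethyl-1,3-dioxolan-4-one | OCC[C@H]1OC(C)(C)OC1=O
F3 | step 5 | 2-[(4R)-2,2-dimethyl-5-oxo-1,3-dioxolan-4-yl]acetaldehyde | O=CC[C@H]1OC(C)(C)OC1=O
F4 | step 5 | (6S)-6-{[(4R)-2,2-dimethyl-5-oxo-1,3-dioxolan-4-yl]methyl}-4-methyl-5,6-dihydro-2H-pyran-2-one | CC1=CC(=O)O[C@H](C[C@H]2OC(C)(C)OC2=O)C1
F5 | step 5 | (1R,4R,6R)-4-{[(4R)-2,2-dimethyl-5-oxo-1,3-dioxolan-4-yl]methyl}-6-methyl-3,7-dioxabicyclo[4.1.0]heptan-2-one | C[C@]1(C[C@@H](C[C@H]2OC(C)(C)OC2=O)OC3=O)O[C@H]13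
F6 | step 5 | (3R,5R)-3-hydroxy-5-{[(2R,3S)-3-(hydroxymethyl)-2-methyloxiran-2-yl]methyl}oxolan-2-one | C[C@]1(C[C@H]2C[C@@H](O)C(=O)O2)O[C@H]1CO
F7 | step 6 | (2S,5R)-2-tert-butyl-5-{[(2S)-6-hydroxy-4-methyl-3,6-dihydro-2H-pyran-2-yl]methyl}-5-methyl-1,3-dioxolan-4-one (both anomers) | CC1=CC(O)O[C@H](C[C@@]2(C)O[C@H](C(C)(C)C)OC2=O)C1
F8 | step 6 | (2S,5R)-2-tert-butyl-5-{[(1R,4S,6R)-2-hydroxy-6-methyl-3,7-dioxabicyclo[4.1.0]heptan-4-yl]methyl}-5-methyl-1,3-dioxolan-4-one (both anomers) | C[C@]1(C[C@@H](C[C@@]2(C)O[C@H](C(C)(C)C)OC2=O)OC3O)O[C@H]13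
F9 | step 7 | methyl (2R,3R)-3-{[(2R,4R)-4-hydroxy-4-methyl-5-oxooxolan-2-yl]methyl}-3-methyloxirane-2-carboxylate | C[C@]1(C[C@H]2C[C@@](C)(O)C(=O)O2)O[C@H]1C(=O)OC
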